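The flavone is disconnected at C4–C4a, so that the pyranone (ring C) is closed last by intramolecular Friedel–Crafts acylation. Ring A enters as a 3,4,5-trimethoxyphenoxy unit whose two ortho carbons are equivalent and each activated by an ortho and a para methoxy group; acylation there can only deliver C4a with the 5,6,7-oxygen pattern. One operation thus forms C4–C4a and ring C at the final oxidation level. The precursor is a (Z)-3-aryl-3-aryloxyacrylic acid, made by oxa-Michael addition of the phenol to a ring B arylpropiolate. The 3'-oxygen travels as an isopropyl ether, stable to acylating acids and cleaved together with the chelated 5-O-methyl group by BCl3.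

Key step: step 8

Remark: the oxa-Michael addition of step 6 is assumed to take the usual anti course, so that 10 carries the ester and the aryloxy group cis (Z); the geometry would be confirmed by NOE before saponification.

Step 1
Reactants: 1 2-hydroxy-3,4-dimethoxybenzaldehyde
Product: 2 2-isopropoxy-3,4-dimethoxybenzaldehyde
Conditions: 2-bromopropane, K2CO3, DMF, 70 °C
Reagents that add atoms: 2-bromopropane, CC(C)Br
Why: Williamson ether synthesis: the phenoxide of the chelated ortho-hydroxy aldehyde should displace bromide in warm DMF, masking the future 3'-oxygen with a group that tolerates peracid, base, palladium and acylating acid.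

Step 2
Reactants: 2 2-isopropoxy-3,4-dimethoxybenzaldehyde
Product: 4 2-isopropoxy-3,4-dimethoxyphenol, via aryl formate 3 (not isolated)
Conditions: mCPBA, CH2Cl2, 0 °C to rt; then K2CO3 (cat.), MeOH, rt
Reagents that add atoms: 3-chloroperoxybenzoic acid (mCPBA), OOC(=O)c1cccc(Cl)c1
Why: Baeyer–Villiger (Dakin-type) oxidation: in the Criegee adduct the electron-rich aryl group, with ortho and para alkoxy donors, should migrate in preference to hydrogen to give formate 3, which mild methanolysis cleaves to the phenol.

Step 3
Reactants: 4 2-isopropoxy-3,4-dimethoxyphenol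
Product: 5 6-iodo-2-isopropoxy-3,4-dimethoxyphenol
Conditions: NIS, MeCN, 0 °C
Reagents that add atoms: N-iodosuccinimide, O=C1CCC(=O)N1I
Why: Electrophilic aromatic iodination: the free hydroxyl is the strongest donor and its para position is blocked by methoxy, so iodine should enter at the only free ortho carbon, C6, which becomes C1' of ring B.

Step 4
Reactants: 5 6-iodo-2-isopropoxy-3,4-dimethoxyphenol
Product: 6 1-iodo-3-isopropoxy-2,4,5-trimethoxybenzene
Conditions: MeI, K2CO3, DMF, rt
Reagents that add atoms: iodomethane, CI
Why: Williamson O-methylation of the hindered phenoxide with a small electrophile should complete the 2',4',5'-trimethoxy pattern and leave the aryl iodide untouched.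

Step 5
Reactants: 6 1-iodo-3-isopropoxy-2,4,5-trimethoxybenzene; 7 ethyl propiolate
Product: 8 ethyl 3-(3-isopropoxy-2,4,5-trimethoxyphenyl)propiolate
Conditions: PdCl2(PPh3)2 (cat.), CuI (cat.), K2CO3, THF, 65 °C, slow addition of excess 7
Reagents that add atoms: none
Why: Sonogashira coupling: oxidative addition of the aryl iodide to zerovalent palladium and transmetalation from the copper acetylide of 7 should give the arylpropiolate, with carbonate in place of an amine base so that aza-Michael addition to the propiolate is excluded.

Step 6
Reactants: 8 ethyl 3-(3-isopropoxy-2,4,5-trimethoxyphenyl)propiolate; 9 3,4,5-trimethoxyphenol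
Product: 10 ethyl (Z)-3-(3-isopropoxy-2,4,5-trimethoxyphenyl)-3-(3,4,5-trimethoxyphenoxy)acrylate (ester and aryloxy group cis)
Conditions: Cs2CO3 (0.2 equiv), DMF, 50 °C
Reagents that add atoms: none
Why: Base-catalysed oxa-Michael addition: the phenoxide of 9 should attack the alkynoate carbon bearing ring B, and protonation of the vinyl anion anti to the new C–O bond should place the aryloxy group cis to the ester with all atoms of both partners retained; any minor E-isomer would be removed by chromatography.

Step 7
Reactants: 10 ethyl (Z)-3-(3-isopropoxy-2,4,5-trimethoxyphenyl)-3-(3,4,5-trimethoxyphenoxy)acrylate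
Product: 11 (Z)-3-(3-isopropoxy-2,4,5-trimethoxyphenyl)-3-(3,4,5-trimethoxyphenoxy)acrylic acid
Conditions: LiOH, THF/MeOH/H2O, rt; then 1 M HCl, 0 °C
Reagents that add atoms: lithium hydroxide, [Li+].[OH-]
Why: Ester saponification by acyl substitution at room temperature, followed by brief cold acidification, should release the acid without hydrolysing the enol ether or disturbing the alkene geometry.

Step 8
Reactants: 11 (Z)-3-(3-isopropoxy-2,4,5-trimethoxyphenyl)-3-(3,4,5-trimethoxyphenoxy)acrylic acid
Product: 13 3'-isopropoxy-5,6,7,2',4',5'-hexamethoxyflavone, via acyl trifluoroacetate 12 (not isolated)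
Conditions: TFAA, CH2Cl2, 0 °C to rt
Reagents that add atoms: none
Why: TFAA converts the acid into the acyl trifluoroacetate 12, whose activated carbonyl carbon (the future C4) is attacked by the ortho carbon of the trimethoxyphenoxy ring (the future C4a) in an intramolecular Friedel–Crafts acylation; loss of trifluoroacetate and of the ring proton restores aromaticity and leaves the 4-pyranone at its final oxidation level. The closest known reactions are the closure of 3-aryloxycinnamic acids to flavones through their acid chlorides or in mineral acid, and the TFAA-mediated closure of 2-aryloxybenzoic acids to xanthones, of which this is the vinylogous case. Ring C closes in a 6-exo-trig mode, the attacked carbonyl being exocyclic to the ring that forms. No stereocentre is created. The step needs chemoselectivity for ring A over ring B and a single regiochemistry on ring A: the Z-alkene holds the acyl group on the side of the aryloxy oxygen, so only ring A can reach it through a six-membered transition state, and the two ortho carbons of the 3,4,5-trimethoxyphenoxy ring are equivalent. The isopropyl and methyl ethers should be inert to TFAA and to the trifluoroacetic acid released.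

Step 9
Reactants: 13 3'-isopropoxy-5,6,7,2',4',5'-hexamethoxyflavone
Product: 14 psiadiarabicin (5,3'-dihydroxy-6,7,2',4',5'-pentamethoxyflavone)
Conditions: BCl3, CH2Cl2, −78 to 0 °C; then H2O
Reagents that add atoms: none
Why: Lewis acid ether cleavage: BCl3 chelates the C4 carbonyl and the peri 5-methoxy oxygen so that chloride demethylates that ether selectively, and it ionises the secondary isopropyl ether much faster than the remaining aryl methyl ethers, so both hydroxyls should be released in one operation after aqueous work-up.

Compound list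
1 | 2-hydroxy-3,4-dimethoxybenzaldehyde | COc1ccc(C=O)c(O)c1OC | starting material
2 | 2-isopropoxy-3,4-dimethoxybenzaldehyde | COc1ccc(C=O)c(OC(C)C)c1OC | intermediate
3 | 2-isopropoxy-3,4-dimethoxyphenyl formate (not isolated) | COc1ccc(OC=O)c(OC(C)C)c1OC | intermediate
4 | 2-isopropoxy-3,4-dimethoxyphenol | COc1ccc(O)c(OC(C)C)c1OC | intermediate
5 | 6-iodo-2-isopropoxy-3,4-dimethoxyphenol | COc1cc(I)c(O)c(OC(C)C)c1OC | intermediate
6 | 1-iodo-3-isopropoxy-2,4,5-trimethoxybenzene | COc1cc(I)c(OC)c(OC(C)C)c1OC | intermediate
7 | ethyl propiolate | CCOC(=O)C#C | starting material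
8 | ethyl 3-(3-isopropoxy-2,4,5-trimethoxyphenyl)propiolate | CCOC(=O)C#Cc1cc(OC)c(OC)c(OC(C)C)c1OC | intermediate
9 | 3,4,5-trimethoxyphenol | COc1cc(O)cc(OC)c1OC | starting material
10 | ethyl (Z)-3-(3-isopropoxy-2,4,5-trimethoxyphenyl)-3-(3,4,5-trimethoxyphenoxy)acrylate | CCOC(=O)/C=C(\Oc1cc(OC)c(OC)c(OC)c1)c1cc(OC)c(OC)c(OC(C)C)c1OC | intermediate
11 | (Z)-3-(3-isopropoxy-2,4,5-trimethoxyphenyl)-3-(3,4,5-trimethoxyphenoxy)acrylic acid | OC(=O)/C=C(\Oc1cc(OC)c(OC)c(OC)c1)c1cc(OC)c(OC)c(OC(C)C)c1OC | intermediate
12 | (Z)-3-(3-isopropoxy-2,4,5-trimethoxyphenyl)-3-(3,4,5-trimethoxyphenoxy)acryloyl trifluoroacetate, mixed anhydride (not isolated) | O=C(/C=C(\Oc1cc(OC)c(OC)c(OC)c1)c1cc(OC)c(OC)c(OC(C)C)c1OC)OC(=O)C(F)(F)F | intermediate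
13 | 3'-isopropoxy-5,6,7,2',4',5'-hexamethoxyflavone, 2-(3-isopropoxy-2,4,5-trimethoxyphenyl)-5,6,7-trimethoxy-4H-chromen-4-one | COc1cc2oc(-c3cc(OC)c(OC)c(OC(C)C)c3OC)cc(=O)c2c(OC)c1OC | intermediate
14 | psiadiarabicin, 5-hydroxy-2-(3-hydroxy-2,4,5-trimethoxyphenyl)-6,7-dimethoxy-4H-chromen-4-one | COc1cc(-c2cc(=O)c3c(O)c(OC)c(OC)cc3o2)c(OC)c(O)c1OC | target

Total step count: 9
Longest linear sequence: 9 steps (1 to 14; 7 and 9 are purchased)

Steps most likely to fail

Step 8. The mixed anhydride may be too weak an electrophile for ring A, so that acylation stalls, or acid released in the flask may erode the alkene geometry and allow closure onto ring B instead. The fallback abandons the C4–C4a closure and builds ring C by the chalcone route; it sets out from 6 and 9 and comes back at 13. Iodine–lithium exchange on 6 (n-BuLi, THF, −78 °C) and a DMF quench should give 3-isopropoxy-2,4,5-trimethoxybenzaldehyde F1. C-Acetylation of 9 ortho to the hydroxyl (AcOH, BF3·OEt2, 80 °C) should give 1-(6-hydroxy-2,3,4-trimethoxyphenyl)ethanone F2. Claisen–Schmidt condensation of F1 with F2 (KOH, EtOH, rt) should give (E)-1-(6-hydroxy-2,3,4-trimethoxyphenyl)-3-(3-isopropoxy-2,4,5-trimethoxyphenyl)prop-2-en-1-one F3. Oxidative cyclisation of F3 (catalytic iodine, DMSO, 120 °C) should then deliver 13.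

Step 6. Reversible addition of phenoxide to the product, or the heating that the electron-rich alkynoate may demand, could scramble the alkene geometry and leave a mixture that cannot be separated cleanly. The fallback gives up kinetic stereocontrol in favour of a closure under which the isomers interconvert; it sets out from 8 and comes back at 13. The addition is run to completion without regard to geometry, giving 10 together with ethyl (E)-3-(3-isopropoxy-2,4,5-trimethoxyphenyl)-3-(3,4,5-trimethoxyphenoxy)acrylate F4. Saponification of the mixture gives 11 together with (E)-3-(3-isopropoxy-2,4,5-trimethoxyphenyl)-3-(3,4,5-trimethoxyphenoxy)acrylic acid F5. The mixed acids are closed in Eaton's reagent (P2O5 in MeSO3H, rt to 40 °C), where C-protonation of the enol ether lets the two forms equilibrate. Only the Z form can reach ring A, and closure to the aromatic pyranone should drain the mixture into 13.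

Step 5. Base- and copper-induced oligomerisation of ethyl propiolate and oxidative homocoupling of the alkyne may outrun oxidative addition of the electron-rich iodide. The fallback separates the coupling from the introduction of the ester; it sets out from 6 and comes back at 8. Sonogashira coupling of 6 with trimethylsilylacetylene (PdCl2(PPh3)2, CuI, Et3N, 50 °C) should give ((3-isopropoxy-2,4,5-trimethoxyphenyl)ethynyl)trimethylsilane F6. Desilylation (K2CO3, MeOH, rt) should give 1-ethynyl-3-isopropoxy-2,4,5-trimethoxybenzene F7. Deprotonation of F7 (n-BuLi, THF, −78 °C) and trapping with ethyl chloroformate should give 8.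

Further compounds
F1 | step 8 | 3-isopropoxy-2,4,5-trimethoxybenzaldehyde | COc1cc(C=O)c(OC)c(OC(C)C)c1OC
F2 | step 8 | 1-(6-hydroxy-2,3,4-trimethoxyphenyl)ethanone | CC(=O)c1c(O)cc(OC)c(OC)c1OC
F3 | step 8 | (E)-1-(6-hydroxy-2,3,4-trimethoxyphenyl)-3-(3-isopropoxy-2,4,5-trimethoxyphenyl)prop-2-en-1-one | COc1cc(/C=C/C(=O)c2c(O)cc(OC)c(OC)c2OC)c(OC)c(OC(C)C)c1OC
F4 | step 6 | ethyl (E)-3-(3-isopropoxy-2,4,5-trimethoxyphenyl)-3-(3,4,5-trimethoxyphenoxy)acrylate | CCOC(=O)/C=C(/Oc1cc(OC)c(OC)c(OC)c1)c1cc(OC)c(OC)c(OC(C)C)c1OC
F5 | step 6 | (E)-3-(3-isopropoxy-2,4,5-trimethoxyphenyl)-3-(3,4,5-trimethoxyphenoxy)acrylic acid | OC(=O)/C=C(/Oc1cc(OC)c(OC)c(OC)c1)c1cc(OC)c(OC)c(OC(C)C)c1OC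
F6 | step 5 | ((3-isopropoxy-2,4,5-trimethoxyphenyl)ethynyl)trimethylsilane | COc1cc(C#C[Si](C)(C)C)c(OC)c(OC(C)C)c1OC
F7 | step 5 | 1-ethynyl-3-isopropoxy-2,4,5-trimethoxybenzene | COc1cc(C#C)c(OC)c(OC(C)C)c1OC
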